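**Retrosynthetic overview**

1. Target 23 ⇐ tris-silyl ether 22 by buffered fluoride desilylation, a near-neutral last step that should leave C3 untouched.
2. 22 ⇐ racemic 3-bromochromanone 7 + arylzinc 21 (from aryl iodide 20): the C3–C6′ bond is formed by a Ni/pybox enantioconvergent Negishi arylation, which joins the two bicycles and sets C3 in one operation.
3. Enabling feature: C3 of the pyranone ring is the only stereocentre and lies α to the C4 ketone beside an unsubstituted C2H2, so a C3–Br bond gives a planar, carbonyl-stabilised radical whose configuration a catalyst can set. The aryl carbon C6′ of the chromene lies ortho to the C5′ oxygen, which directs its metalation.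
4. Ring order: the pyranone ring is closed first on phloroglucinol (Friedel–Crafts acylation, then O-alkylation). The 2H-pyran ring of the chromene is made by Knoevenagel/oxa-6π on cyclohexane-1,3-dione and its carbocycle is then aromatised to the B ring. The two bicycles are joined last.

Key step: step 10

Assumption: the stereocentre as drawn is (3R) (CIP order C4 > C2 > aryl > H). The sense of induction of the pybox ligand is not known for this substrate class, so the ligand antipode that gives 3R is to be assigned on the first run.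

**Route**

Step 1
Reactants: 1 phloroglucinol (benzene-1,3,5-triol); 2 3-chloropropanoic acid
Product: 4 5,7-dihydroxychroman-4-one, via 3-chloropropanoyl phloroglucinol 3 (not isolated)
Conditions: TfOH, 80 °C; then 2 M aq NaOH, 0 °C → rt; acidify to pH 3
Reagents that add atoms: none
Why: Friedel–Crafts acylation of the symmetrical, very nucleophilic triol (all ring positions equivalent) followed by intramolecular Williamson etherification (6-exo-tet) should close the pyranone ring.

Step 2
Reactants: 4 5,7-dihydroxychroman-4-one
Product: 5 5,7-bis[(tert-butyldimethylsilyl)oxy]chroman-4-one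
Conditions: TBSCl (2.5 equiv), imidazole, DMAP (cat.), DMF, rt → 40 °C
Reagents that add atoms: tert-butyldimethylsilyl chloride (TBSCl), CC(C)(C)[Si](C)(C)Cl
Why: Standard phenol silylation, with excess reagent and warming for the chelated 5-OH; it should mask both acidic phenols against the arylzinc and shield C6/C8 of the A ring.

Step 3
Reactants: 5 5,7-bis[(tert-butyldimethylsilyl)oxy]chroman-4-one
Product: 7 rac-3-bromo-5,7-bis[(tert-butyldimethylsilyl)oxy]chroman-4-one, via trimethylsilyl enol ether 6 (not isolated)
Conditions: LiHMDS, TMSCl, THF, −78 °C; then NBS, THF, −78 °C; pH 7 buffer work-up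
Reagents that add atoms: N-bromosuccinimide (NBS), O=C1CCC(=O)N1Br
Why: α-Bromination of a silyl enol ether; the enol silane should react with NBS at −78 °C far faster than the silyl-shielded arene, and the racemic bromide is what the enantioconvergent step needs.

Step 4
Reactants: 8 cyclohexane-1,3-dione; 9 3-methylbut-2-enal (prenal)
Product: 11 2,2-dimethyl-2,6,7,8-tetrahydro-5H-chromen-5-one, via Knoevenagel oxatriene 10 (not isolated)
Conditions: ethylenediammonium diacetate (10 mol%), MeOH, rt → 50 °C
Reagents that add atoms: none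
Why: Knoevenagel condensation followed by oxa-6π electrocyclisation of the 1-oxatriene should build the 2,2-dimethyl-2H-pyran ring.

Step 5
Reactants: 11 2,2-dimethyl-2,6,7,8-tetrahydro-5H-chromen-5-one
Product: 15 2,2-dimethyl-2H-chromen-5-ol, via 6-phenylselanyl ketone 12 (not isolated), via selenoxide 13 (not isolated), via dienone tautomer 14 (not isolated)
Conditions: LDA, THF, −78 °C; PhSeCl; then 30% aq H2O2, pyridine, CH2Cl2, 0 °C → rt
Reagents that add atoms: none
Why: Kinetic α′-deprotonation of the vinylogous ester at C6, selenenylation, selenoxide syn-elimination and tautomerisation of the dienone should aromatise the carbocycle and leave the only free OH at C5.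

Step 6
Reactants: 15 2,2-dimethyl-2H-chromen-5-ol
Product: 16 5-(methoxymethoxy)-2,2-dimethyl-2H-chromene
Conditions: MOMCl, i-Pr2NEt, CH2Cl2, 0 °C → rt
Reagents that add atoms: chloromethyl methyl ether (MOMCl), COCCl
Why: Williamson-type O-alkylation installs the acetal as an ortho-directing group for the next step.

Step 7
Reactants: 16 5-(methoxymethoxy)-2,2-dimethyl-2H-chromene
Product: 18 6-iodo-5-(methoxymethoxy)-2,2-dimethyl-2H-chromene, via aryllithium 17 (not isolated)
Conditions: n-BuLi, TMEDA, THF, −20 → 0 °C; then I2, THF, −78 °C → rt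
Reagents that add atoms: iodine, II
Why: Directed ortho-metalation; the chelating OMOM group at C5 should steer lithiation to C6, its only free ortho position, in preference to C8 beside the hindered ring oxygen, and iodine traps the aryllithium.

Step 8
Reactants: 18 6-iodo-5-(methoxymethoxy)-2,2-dimethyl-2H-chromene
Product: 19 6-iodo-2,2-dimethyl-2H-chromen-5-ol
Conditions: conc. HCl (cat.), MeOH, 40 °C
Reagents that add atoms: none
Why: Acid-catalysed acetal exchange with methanol frees the phenol before any stereocentre exists, so that the later deprotection can be fluoride-based.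

Step 9
Reactants: 19 6-iodo-2,2-dimethyl-2H-chromen-5-ol
Product: 20 tert-butyl[(6-iodo-2,2-dimethyl-2H-chromen-6-yl-5-oxy)]dimethylsilane, i.e. the 5-O-TBS ether of 19
Conditions: TBSCl, imidazole, DMF, rt → 40 °C
Reagents that add atoms: tert-butyldimethylsilyl chloride (TBSCl), CC(C)(C)[Si](C)(C)Cl
Why: Standard silylation; the silyl ether tolerates zinc insertion (no aryllithium is formed, so no silyl migration to carbon is expected) and is removable by fluoride.

Step 10
Reactants: 7 rac-3-bromo-5,7-bis[(tert-butyldimethylsilyl)oxy]chroman-4-one; 20 5-O-TBS-6-iodo-2,2-dimethyl-2H-chromene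
Product: 22 (3R)-5,7-bis[(tert-butyldimethylsilyl)oxy]-3-{5-[(tert-butyldimethylsilyl)oxy]-2,2-dimethyl-2H-chromen-6-yl}chroman-4-one, via arylzinc iodide 21 (not isolated)
Conditions: 20, activated Zn dust, LiCl, THF, 50 °C; then 7, NiCl2·glyme (10 mol%), chiral pybox ligand (13 mol%), glyme/THF, −30 °C; cold aq NH4Cl quench
Reagents that add atoms: none
Why: Proposed new method: the nickel/pybox-catalysed stereoconvergent Negishi arylation of racemic acyclic α-bromo ketones (the closest known reaction type) is extended to a cyclic α-bromo chroman-4-one with a β-aryloxy bond and to an ortho-siloxy arylzinc. The aryl–Ni(I) species formed by transmetalation should abstract bromine from either enantiomer of 7 to give the same planar C3 radical, stabilised by the C4 carbonyl; capture by the chiral aryl–Ni(II) complex and reductive elimination from Ni(III) form the C3–C6′ bond, so two carbons that are both nucleophilic by nature (enol carbon and oxygenated arene carbon) are joined through polarity reversal at C3. No ring is closed in this step. The new stereocentre C3 is set under catalyst control by the C2-symmetric pybox ligand on nickel, both enantiomers of the bromide converging on the 3R product. The step needs radical capture to outrun β-scission of the C2–O1 bond and loss of HBr to the chromone, which the half-chair pyranone ring should secure because the C2–O1 bond lies near the nodal plane of the C3 radical. It also needs the acidic C3–H of the product to survive, which the weakly basic arylzinc at −30 °C should allow.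

Step 11
Reactants: 22 (3R)-tris-TBS isoflavanone
Product: 23 (3R)-5,7-dihydroxy-3-(5-hydroxy-2,2-dimethyl-2H-chromen-6-yl)chroman-4-one
Conditions: TBAF/AcOH (1:1, 3.5 equiv), THF, 0 °C; pH 6 buffer work-up
Reagents that add atoms: none
Why: Fluoride-mediated cleavage of the three aryl Si–O bonds; the acetic acid buffer keeps the medium near neutral so that C3–H should not enolise, and the chromene double bond is inert to these conditions.

**Compound list**

1 | phloroglucinol | Oc1cc(O)cc(O)c1 | starting material
2 | 3-chloropropanoic acid | OC(=O)CCCl | starting material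
3 | 3-chloro-1-(2,4,6-trihydroxyphenyl)propan-1-one | O=C(CCCl)c1c(O)cc(O)cc1O | intermediate
4 | 5,7-dihydroxychroman-4-one | O=C1CCOc2cc(O)cc(O)c12 | intermediate
5 | 5,7-bis[(tert-butyldimethylsilyl)oxy]chroman-4-one | O=C1CCOc2cc(O[Si](C)(C)C(C)(C)C)cc(O[Si](C)(C)C(C)(C)C)c12 | intermediate
6 | 5,7-bis[(tert-butyldimethylsilyl)oxy]-4-(trimethylsilyloxy)-2H-chromene | C[Si](C)(C)OC1=CCOc2cc(O[Si](C)(C)C(C)(C)C)cc(O[Si](C)(C)C(C)(C)C)c12 | intermediate
7 | rac-3-bromo-5,7-bis[(tert-butyldimethylsilyl)oxy]chroman-4-one (racemate) | O=C1C(Br)COc2cc(O[Si](C)(C)C(C)(C)C)cc(O[Si](C)(C)C(C)(C)C)c12 | intermediate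
8 | cyclohexane-1,3-dione | O=C1CCCC(=O)C1 | starting material
9 | 3-methylbut-2-enal | CC(C)=CC=O | starting material
10 | 2-(3-methylbut-2-en-1-ylidene)cyclohexane-1,3-dione | CC(C)=CC=C1C(=O)CCCC1=O | intermediate
11 | 2,2-dimethyl-2,6,7,8-tetrahydro-5H-chromen-5-one | CC1(C)C=CC2=C(CCCC2=O)O1 | intermediate
12 | rac-2,2-dimethyl-6-(phenylselanyl)-2,6,7,8-tetrahydro-5H-chromen-5-one | CC1(C)C=CC2=C(CCC([Se]c3ccccc3)C2=O)O1 | intermediate
13 | 2,2-dimethyl-6-(phenylseleninyl)-2,6,7,8-tetrahydro-5H-chromen-5-one (mixture of stereoisomers) | CC1(C)C=CC2=C(CCC([Se](=O)c3ccccc3)C2=O)O1 | intermediate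
14 | 2,2-dimethyl-2,8-dihydro-5H-chromen-5-one | CC1(C)C=CC2=C(CC=CC2=O)O1 | intermediate
15 | 2,2-dimethyl-2H-chromen-5-ol | CC1(C)C=Cc2c(O)cccc2O1 | intermediate
16 | 5-(methoxymethoxy)-2,2-dimethyl-2H-chromene | CC1(C)C=Cc2c(OCOC)cccc2O1 | intermediate
17 | [5-(methoxymethoxy)-2,2-dimethyl-2H-chromen-6-yl]lithium | CC1(C)C=Cc2c(OCOC)c([Li])ccc2O1 | intermediate
18 | 6-iodo-5-(methoxymethoxy)-2,2-dimethyl-2H-chromene | CC1(C)C=Cc2c(OCOC)c(I)ccc2O1 | intermediate
19 | 6-iodo-2,2-dimethyl-2H-chromen-5-ol | CC1(C)C=Cc2c(O)c(I)ccc2O1 | intermediate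
20 | tert-butyl[(6-iodo-2,2-dimethyl-2H-chromen-5-yl)oxy]dimethylsilane | CC1(C)C=Cc2c(O[Si](C)(C)C(C)(C)C)c(I)ccc2O1 | intermediate
21 | {5-[(tert-butyldimethylsilyl)oxy]-2,2-dimethyl-2H-chromen-6-yl}zinc iodide | CC1(C)C=Cc2c(O[Si](C)(C)C(C)(C)C)c([Zn]I)ccc2O1 | intermediate
22 | (3R)-5,7-bis[(tert-butyldimethylsilyl)oxy]-3-{5-[(tert-butyldimethylsilyl)oxy]-2,2-dimethyl-2H-chromen-6-yl}chroman-4-one | CC1(C)C=Cc2c(ccc([C@@H]3COc4cc(O[Si](C)(C)C(C)(C)C)cc(O[Si](C)(C)C(C)(C)C)c4C3=O)c2O[Si](C)(C)C(C)(C)C)O1 | intermediate
23 | (3R)-5,7-dihydroxy-3-(5-hydroxy-2,2-dimethyl-2H-chromen-6-yl)chroman-4-one | CC1(C)C=Cc2c(ccc([C@@H]3COc4cc(O)cc(O)c4C3=O)c2O)O1 | target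

**Step count and risks**

Total steps: 11. Longest linear sequence: 8 steps (steps 4–11, from cyclohexane-1,3-dione); the chromanone branch (steps 1–3) joins at step 10.

Steps most likely to fail:

1. Step 10 (Proposed new method). Transmetalation of the hindered ortho-siloxy arylzinc may be slow, so that the C3 radical is reduced, opens the ring by loss of the β-aryloxy group, or loses HBr before it is captured; facial discrimination of a cyclic radical by the pybox–nickel complex may also be poor. Fallback with known chemistry, setting out from 5 and 20 and returning at 22: palladium-catalysed ketone α-arylation of chromanone 5 with iodide 20 (Pd2(dba)3, bulky phosphine, NaOt-Bu, toluene, 70 °C) should give the racemic tris-silyl isoflavanone F1. Noyori-type asymmetric transfer hydrogenation under dynamic kinetic resolution (Ru(p-cymene)(TsDPEN)Cl, HCO2H/Et3N, catalyst antipode chosen accordingly) should then give the (3R,4R)-cis-isoflavan-4-ol F2, in which C3 is fixed while the ketone racemises. Oxidation with Dess–Martin periodinane (NaHCO3, CH2Cl2, 0 °C) should return 22 without touching C3.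

2. Step 7. Lithiation may compete at C8 beside the ring oxygen or at the vinylic C4 peri to the acetal, or butyllithium may add to the styrene-type double bond. Fallback, setting out from 15 and returning at 20: amine-directed ortho-bromination of the free phenol (NBS, cat. i-Pr2NH, CH2Cl2, 0 °C) should give 6-bromo-2,2-dimethyl-2H-chromen-5-ol F3. Silylation (TBSCl, imidazole, DMF) gives the bromo silyl ether F4, and a copper-catalysed aromatic Finkelstein exchange (CuI, NaI, trans-N,N′-dimethylcyclohexane-1,2-diamine, dioxane, 110 °C) converts it into iodide 20, which bypasses 16–19.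

3. Step 3. Electrophilic bromination of the electron-rich A ring at C6/C8 may compete with the enol silane, and the bromide may lose HBr to the chromone on work-up. Fallback, setting out from 5 and returning at 7: enolate hydroxylation (LiHMDS, THF, −78 °C; 2-(phenylsulfonyl)-3-phenyloxaziridine) should give rac-3-hydroxy-5,7-bis[(tert-butyldimethylsilyl)oxy]chroman-4-one F5, so that no electrophilic bromine meets the arene. An Appel reaction (CBr4, PPh3, CH2Cl2, 0 °C) then exchanges the hydroxyl for bromide under neutral conditions to give 7.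

**Further compounds**

F1 | step 10 | rac-5,7-bis[(tert-butyldimethylsilyl)oxy]-3-{5-[(tert-butyldimethylsilyl)oxy]-2,2-dimethyl-2H-chromen-6-yl}chroman-4-one | CC1(C)C=Cc2c(ccc(C3COc4cc(O[Si](C)(C)C(C)(C)C)cc(O[Si](C)(C)C(C)(C)C)c4C3=O)c2O[Si](C)(C)C(C)(C)C)O1
F2 | step 10 | (3R,4R)-5,7-bis[(tert-butyldimethylsilyl)oxy]-3-{5-[(tert-butyldimethylsilyl)oxy]-2,2-dimethyl-2H-chromen-6-yl}chroman-4-ol | CC1(C)C=Cc2c(ccc([C@@H]3COc4cc(O[Si](C)(C)C(C)(C)C)cc(O[Si](C)(C)C(C)(C)C)c4[C@@H]3O)c2O[Si](C)(C)C(C)(C)C)O1
F3 | step 7 | 6-bromo-2,2-dimethyl-2H-chromen-5-ol | CC1(C)C=Cc2c(O)c(Br)ccc2O1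
F4 | step 7 | [(6-bromo-2,2-dimethyl-2H-chromen-5-yl)oxy](tert-butyl)dimethylsilane | CC1(C)C=Cc2c(O[Si](C)(C)C(C)(C)C)c(Br)ccc2O1
F5 | step 3 | rac-5,7-bis[(tert-butyldimethylsilyl)oxy]-3-hydroxychroman-4-one | O=C1C(O)COc2cc(O[Si](C)(C)C(C)(C)C)cc(O[Si](C)(C)C(C)(C)C)c12
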